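**Assumption:** the target has no stereocentre and no configurationally stable axis, so it is made as the single achiral compound; genistein is taken as a cheap commercial starting material.

## Retrosynthetic overview

1. Target 7 comes from its tri-O-methyl ether 6 by global O-demethylation (last step, no skeletal change).
2. Key disconnection: the diaryl ether C8–O bond of 6, made late and convergently by Cu-catalysed O-arylation of the 4'-OH of 8-chlorogenistein 4 with the 8-iodide 5.
3. Both halves come from one precursor, tri-O-methylgenistein 2 (from genistein 1): C8-chlorination then demethylation gives 4; C8-iodination gives 5.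
4. No ring is built: both chromone ring systems and all benzene rings come intact from genistein; only C–Cl, C–I and C–O bonds are formed.

## Route

Step 1
Reactants: 1 genistein
Product: 2 5,7-dimethoxy-3-(4-methoxyphenyl)-4H-chromen-4-one (tri-O-methylgenistein)
Conditions: Me2SO4 (6 equiv), K2CO3 (8 equiv), acetone, reflux, 36 h
Reagents that add atoms: dimethyl sulfate, COS(=O)(=O)OC
Why: Exhaustive Williamson O-methylation, with excess reagent and prolonged reflux forcing the hydrogen-bonded 5-OH to react as well; no stereocentre is involved.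

Step 2
Reactants: 2 5,7-dimethoxy-3-(4-methoxyphenyl)-4H-chromen-4-one
Product: 3 8-chloro-5,7-dimethoxy-3-(4-methoxyphenyl)-4H-chromen-4-one
Conditions: NCS (1.05 equiv), TFA (0.3 equiv), MeCN, 0 °C to rt
Reagents that add atoms: N-chlorosuccinimide, O=C1CCC(=O)N1Cl
Why: Electrophilic aromatic chlorination, expected at C8 by analogy with the C8 preference of 5,7-dialkoxychromones (C8 is ortho to 7-OMe and the ring oxygen and para to 5-OMe, whereas C6 is crowded between two OMe groups), and faster than attack on the 4-methoxyphenyl ring.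

Step 3
Reactants: 3 8-chloro-5,7-dimethoxy-3-(4-methoxyphenyl)-4H-chromen-4-one
Product: 4 8-chloro-5,7-dihydroxy-3-(4-hydroxyphenyl)-4H-chromen-4-one (8-chlorogenistein)
Conditions: BBr3 (9 equiv), CH2Cl2, −78 °C to rt, 24 h; then H2O
Reagents that add atoms: none
Why: Lewis-acid aryl methyl ether cleavage (bromide attacks the O-methyl of the boron-complexed ether), which leaves the aryl chloride and the chromone untouched.

Step 4
Reactants: 2 5,7-dimethoxy-3-(4-methoxyphenyl)-4H-chromen-4-one
Product: 5 8-iodo-5,7-dimethoxy-3-(4-methoxyphenyl)-4H-chromen-4-one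
Conditions: NIS (1.1 equiv), TFA (0.3 equiv), MeCN, rt, dark
Reagents that add atoms: N-iodosuccinimide, O=C1CCC(=O)N1I
Why: Electrophilic aromatic iodination with acid-activated NIS, with the same C8 preference as in step 2 and clean mono-substitution because of the size of iodine.

Step 5
Reactants: 4 8-chloro-5,7-dihydroxy-3-(4-hydroxyphenyl)-4H-chromen-4-one; 5 8-iodo-5,7-dimethoxy-3-(4-methoxyphenyl)-4H-chromen-4-one (1.2 equiv)
Product: 6 8-chloro-3-[4-({5,7-dimethoxy-3-(4-methoxyphenyl)-4-oxo-4H-chromen-8-yl}oxy)phenyl]-5,7-dihydroxy-4H-chromen-4-one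
Conditions: CuI (20 mol%), picolinic acid (40 mol%), K3PO4 (3 equiv), DMSO, 90 °C, Ar, 24 h; aq. HCl work-up
Reagents that add atoms: none
Why: Proposed new method: a protecting-group-free, site-selective Ullmann-type O-arylation in which excess K3PO4 turns 4 into its 7,4'-diphenoxide; the 7-phenoxide is a weakly basic vinylogous carboxylate flanked by Cl and the 5-OH stays locked in its hydrogen bond to C4=O, so only the most basic, unhindered 4'-phenoxide forms the picolinate-ligated Cu(I) aryloxide, which adds oxidatively into the C8–I bond of 5 (C–Cl is inert to Cu) and closes the C–O bond by reductive elimination from Cu(III); the closest known reaction type is the CuI/picolinic acid Ullmann diaryl ether synthesis with ortho-disubstituted aryl iodides, with the dianion-controlled 4'-O-alkylation of 5,7,4'-trihydroxyisoflavones as the selectivity analogue, but neither an unprotected trihydroxyisoflavone nucleophile nor a 2,6-dioxygenated 8-iodochromone electrophile has been used in it.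

Step 6
Reactants: 6 8-chloro-3-[4-({5,7-dimethoxy-3-(4-methoxyphenyl)-4-oxo-4H-chromen-8-yl}oxy)phenyl]-5,7-dihydroxy-4H-chromen-4-one
Product: 7 Bisoflavolin I, 8-chloro-3-[4-({5,7-dihydroxy-3-(4-hydroxyphenyl)-4-oxo-4H-chromen-8-yl}oxy)phenyl]-5,7-dihydroxy-4H-chromen-4-one
Conditions: BBr3 (12 equiv), CH2Cl2, −78 °C to 35 °C, 36 h; then H2O
Reagents that add atoms: none
Why: Global BBr3 O-demethylation of the three aryl methyl ethers, under which diaryl ether C–O bonds, the aryl chloride and both chromones are stable.

## Compound list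

1 | genistein, 5,7-dihydroxy-3-(4-hydroxyphenyl)-4H-chromen-4-one | O=c1c(-c2ccc(O)cc2)coc2cc(O)cc(O)c12 | starting material
2 | 5,7-dimethoxy-3-(4-methoxyphenyl)-4H-chromen-4-one | COc1ccc(-c2coc3cc(OC)cc(OC)c3c2=O)cc1 | intermediate
3 | 8-chloro-5,7-dimethoxy-3-(4-methoxyphenyl)-4H-chromen-4-one | COc1ccc(-c2coc3c(Cl)c(OC)cc(OC)c3c2=O)cc1 | intermediate
4 | 8-chloro-5,7-dihydroxy-3-(4-hydroxyphenyl)-4H-chromen-4-one (8-chlorogenistein) | O=c1c(-c2ccc(O)cc2)coc2c(Cl)c(O)cc(O)c12 | intermediate
5 | 8-iodo-5,7-dimethoxy-3-(4-methoxyphenyl)-4H-chromen-4-one | COc1ccc(-c2coc3c(I)c(OC)cc(OC)c3c2=O)cc1 | intermediate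
6 | 8-chloro-3-[4-({5,7-dimethoxy-3-(4-methoxyphenyl)-4-oxo-4H-chromen-8-yl}oxy)phenyl]-5,7-dihydroxy-4H-chromen-4-one | O=c1c(-c2ccc(Oc3c(OC)cc(OC)c4c(=O)c(-c5ccc(OC)cc5)coc34)cc2)coc2c(Cl)c(O)cc(O)c12 | intermediate
7 | Bisoflavolin I (achiral, no stereocentre) | O=c1c(-c2ccc(Oc3c(O)cc(O)c4c(=O)c(-c5ccc(O)cc5)coc34)cc2)coc2c(Cl)c(O)cc(O)c12 | target

## Step count and risks

Total step count: 6.
Longest linear sequence: 5 steps (steps 1, 2, 3, 5, 6: 1 → 2 → 3 → 4 → 6 → 7); step 4 is a one-step branch from 2.

**Most likely to fail, 1: step 5 (the proposed new coupling).** Possible failures are copper sequestration by the 5-OH/4-oxo chelate, competing 7-O-arylation, or hydrodeiodination of the hindered electron-rich iodide. The fallback uses only known chemistry and removes the site-selectivity question by protection. It sets out from 4: selective methylation of the most acidic 7-OH (MeI 1.05 equiv, KHCO3, DMF, rt) gives 8-chloro-5-hydroxy-3-(4-hydroxyphenyl)-7-methoxy-4H-chromen-4-one F1, whose only free non-chelated phenol is the 4'-OH. A classical ligand-assisted Ullmann ether synthesis of this mono-phenol with 5 (CuI, N,N-dimethylglycine hydrochloride, Cs2CO3, dioxane, 100 °C, which can be pushed to stoichiometric copper) gives 8-chloro-3-[4-({5,7-dimethoxy-3-(4-methoxyphenyl)-4-oxo-4H-chromen-8-yl}oxy)phenyl]-5-hydroxy-7-methoxy-4H-chromen-4-one F2. Its four methyl ethers are cleaved with BBr3 as in step 6, and the fallback comes back to the route at 7.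

**Most likely to fail, 2: step 2 (C8 chlorination).** NCS is the least selective of the halogenating agents used and could give C6/C8 mixtures, 6,8-dichlorination or some chlorination of the anisole ring. The fallback replaces electrophilic chlorination by halogen exchange. It sets out from 5, whose C8 regiochemistry comes from the more selective iodination, and heats it with CuCl (3 equiv) in DMF at 140 °C (copper-mediated aryl iodide to aryl chloride exchange). It comes back to the route at 3 and makes no new compound (F0).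

**Most likely to fail, 3: step 6 (global demethylation).** The 7-OMe and 4'-OMe groups cleave slowly and the polyphenolic product is exposed to a large excess of BBr3 for a long time. The fallback changes the protecting group so that the last step is a mild debenzylation. It sets out from 1: perbenzylation (BnBr, K2CO3, DMF, 80 °C) gives 5,7-bis(benzyloxy)-3-[4-(benzyloxy)phenyl]-4H-chromen-4-one F3. Iodination (NIS, cat. TFA, MeCN) gives 5,7-bis(benzyloxy)-3-[4-(benzyloxy)phenyl]-8-iodo-4H-chromen-4-one F4. Coupling with 4 under the step 5 conditions gives 3-[4-({5,7-bis(benzyloxy)-3-[4-(benzyloxy)phenyl]-4-oxo-4H-chromen-8-yl}oxy)phenyl]-8-chloro-5,7-dihydroxy-4H-chromen-4-one F5. BCl3 with pentamethylbenzene (CH2Cl2, −78 °C) removes the benzyl groups without touching C–Cl, and the fallback comes back to the route at 7.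

## Further compounds

F1 | step 5 | 8-chloro-5-hydroxy-3-(4-hydroxyphenyl)-7-methoxy-4H-chromen-4-one | COc1cc(O)c2c(=O)c(-c3ccc(O)cc3)coc2c1Cl
F2 | step 5 | 8-chloro-3-[4-({5,7-dimethoxy-3-(4-methoxyphenyl)-4-oxo-4H-chromen-8-yl}oxy)phenyl]-5-hydroxy-7-methoxy-4H-chromen-4-one | COc1cc(O)c2c(=O)c(-c3ccc(Oc4c(OC)cc(OC)c5c(=O)c(-c6ccc(OC)cc6)coc45)cc3)coc2c1Cl
F0 | step 2 | none | none
F3 | step 6 | 5,7-bis(benzyloxy)-3-[4-(benzyloxy)phenyl]-4H-chromen-4-one | O=c1c(-c2ccc(OCc3ccccc3)cc2)coc2cc(OCc3ccccc3)cc(OCc3ccccc3)c12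
F4 | step 6 | 5,7-bis(benzyloxy)-3-[4-(benzyloxy)phenyl]-8-iodo-4H-chromen-4-one | O=c1c(-c2ccc(OCc3ccccc3)cc2)coc2c(I)c(OCc3ccccc3)cc(OCc3ccccc3)c12
F5 | step 6 | 3-[4-({5,7-bis(benzyloxy)-3-[4-(benzyloxy)phenyl]-4-oxo-4H-chromen-8-yl}oxy)phenyl]-8-chloro-5,7-dihydroxy-4H-chromen-4-one | O=c1c(-c2ccc(Oc3c(OCc4ccccc4)cc(OCc4ccccc4)c4c(=O)c(-c5ccc(OCc6ccccc6)cc5)coc34)cc2)coc2c(Cl)c(O)cc(O)c12
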